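## Retrosynthetic overview

- The target is a trimer: an oxyresveratrol unit C and two resveratrol units B and A, joined by two trans-(2S,3S)-2,3-diaryl-4-hydroxy-2,3-dihydrobenzofurans (ring 2 from B + C, ring 1 from A + B).
- Enabling feature: in each dihydrofuran (O1–C2–C3–C3a–C7a), C3a lies between the two oxygen-bearing carbons C4 (OH) and C7a (O1) of a resorcinol ring. That benzene ring is therefore a masked cyclohexane-1,3-dione: its C2 becomes the carbene carbon of a 2-diazo-1,3-dione and one enol oxygen becomes O1. The para oxygen of the aryl group on C2 polarises the partner stilbene.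
- Key disconnection, used twice with the same reagent: formal [3+2] cycloaddition of a 5-styryl-2-diazocyclohexane-1,3-dione with an E-stilbene (forms C3a–C3 and O1–C2), then dehydrogenation of the cyclohexenone to the phenol, which turns the isolated styryl group of the reagent into the next stilbene. A pivalate keeps the styryl group of the reagent unreactive; a silyl ether activates the stilbene that has to react.
- Ring order: cyclohexane-1,3-dione of the reagent (Michael–Claisen), dihydrofuran ring 2 (step 7), benzene ring of unit B (step 8), dihydrofuran ring 1 (step 11), benzene ring of unit A (step 12), global deprotection.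

Key step: step 11

Remark: the sense of induction of the chiral dirhodium catalyst cannot be predicted with certainty. The enantiomer of the tert-leucinate catalyst that is found to give the (2S,3S) series is used in steps 7 and 11.

Remark: both annulations use the same catalyst sense, so material with the wrong ring 2 configuration should end mainly as a separable diastereomer after the second annulation.

Remark: the acetal carbon of the oxanyl ether and C6 of the two tetrahydrobenzofuranones are uncontrolled and are removed later.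

Abbreviations: TBS = tert-butyldimethylsilyl; Piv = pivaloyl; Rh2(NTTL)4 = dirhodium tetrakis[N-(1,8-naphthaloyl)-tert-leucinate].

## Route

Step 1
Reactants: 1 (E)-3-(4-hydroxyphenyl)prop-2-enal
Product: 2 (E)-3-[4-(oxan-2-yloxy)phenyl]prop-2-enal
Conditions: 3,4-dihydro-2H-pyran, pyridinium p-toluenesulfonate (cat.), CH2Cl2, rt
Reagents that add atoms: 3,4-dihydro-2H-pyran, C1=COCCC1
Why: acid-catalysed addition of the phenol to the enol ether (tetrahydropyranyl acetal formation) should give a base-stable phenol protection for steps 2 and 3 without touching the enal.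

Step 2
Reactants: 2 (E)-3-[4-(oxan-2-yloxy)phenyl]prop-2-enal; 3 1-(triphenylphosphoranylidene)propan-2-one
Product: 4 (3E,5E)-6-[4-(oxan-2-yloxy)phenyl]hexa-3,5-dien-2-one
Conditions: toluene, 90 °C
Reagents that add atoms: none
Why: Wittig olefination with a stabilised ylide should give the new enone double bond E under neutral conditions and leave the existing E-alkene unchanged.

Step 3
Reactants: 4 (3E,5E)-6-[4-(oxan-2-yloxy)phenyl]hexa-3,5-dien-2-one; 5 diethyl malonate
Product: 8 5-[(E)-2-(4-hydroxyphenyl)ethenyl]cyclohexane-1,3-dione, via cyclised keto ester 6 (not isolated), via keto acid 7 (not isolated)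
Conditions: NaOEt, EtOH, reflux; then 2 M NaOH (aq), reflux, EtOH distilled off; then 2 M HCl to pH 2, THF–H2O, 50 °C
Reagents that add atoms: none
Why: Michael addition of malonate to the enone beta-carbon, intramolecular Claisen condensation of the methyl ketone onto an ester, saponification and decarboxylation of the beta-keto acid are the classical route to 5-substituted cyclohexane-1,3-diones, and the final acid also hydrolyses the aryl tetrahydropyranyl acetal.

Step 4
Reactants: 8 5-[(E)-2-(4-hydroxyphenyl)ethenyl]cyclohexane-1,3-dione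
Product: 9 2-diazo-5-[(E)-2-(4-hydroxyphenyl)ethenyl]cyclohexane-1,3-dione
Conditions: 4-acetamidobenzenesulfonyl azide, Et3N, MeCN, 0 °C to rt
Reagents that add atoms: 4-acetamidobenzenesulfonyl azide, CC(=O)Nc1ccc(cc1)S(=O)(=O)N=[N+]=[N-]
Why: Regitz diazo transfer should occur only at the acidic C2 methylene of the 1,3-dione, the phenol being a spectator under amine base.

Step 5
Reactants: 9 2-diazo-5-[(E)-2-(4-hydroxyphenyl)ethenyl]cyclohexane-1,3-dione
Product: 10 4-[(E)-2-(4-diazo-3,5-dioxocyclohexyl)ethenyl]phenyl pivalate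
Conditions: t-BuCOCl, Et3N, DMAP (cat.), CH2Cl2, 0 °C
Reagents that add atoms: pivaloyl chloride, CC(C)(C)C(=O)Cl
Why: O-acylation of the only remaining O–H (the dione no longer has an enol) should give the pivalate, which removes the O–H from carbenoid insertion and makes the styryl group of the reagent electron-poor.

Step 6
Reactants: 11 oxyresveratrol, 4-[(E)-2-(3,5-dihydroxyphenyl)ethenyl]benzene-1,3-diol
Product: 12 (E)-1-[2,4-bis(TBSO)phenyl]-2-[3,5-bis(TBSO)phenyl]ethene
Conditions: TBSCl, imidazole, DMF, rt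
Reagents that add atoms: tert-butyldimethylsilyl chloride, CC(C)(C)[Si](C)(C)Cl
Why: exhaustive silylation of the four phenols removes all O–H bonds while keeping the ortho and para oxygens of the 2,4-dioxygenated ring as donors that activate and polarise the alkene.

Step 7
Reactants: 12 (E)-1-[2,4-bis(TBSO)phenyl]-2-[3,5-bis(TBSO)phenyl]ethene; 10 4-[(E)-2-(4-diazo-3,5-dioxocyclohexyl)ethenyl]phenyl pivalate
Product: 13 4-{(E)-2-[(2S,3S)-2-[2,4-bis(TBSO)phenyl]-3-[3,5-bis(TBSO)phenyl]-4-oxo-2,3,4,5,6,7-hexahydro-1-benzofuran-6-yl]ethenyl}phenyl pivalate (both C6 epimers)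
Conditions: Rh2(NTTL)4 (2 mol %; catalyst enantiomer chosen for 13), PhCF3, 60 °C, slow addition of 10
Reagents that add atoms: none
Why: Proposed new method: the same catalyst-controlled formal [3+2] cycloaddition as in step 11 (rhodium carbenoid of 10 attacked by the alkene carbon bearing the 3,5-disilyloxyphenyl ring, cation on the carbon bearing the 2,4-disilyloxyphenyl ring stabilised by its ortho and para oxygens, trans closure by the enolate oxygen), the closest known reaction type being the Rh2(OAc)4-catalysed dihydrofuran annulation of 2-diazocyclohexane-1,3-diones with enol ethers and aryl alkenes; C3 of ring 2 is set by the catalyst in the C–C bond formation and C2 by the trans ring closure.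

Step 8
Reactants: 13 4-{(E)-2-[(2S,3S)-2-[2,4-bis(TBSO)phenyl]-3-[3,5-bis(TBSO)phenyl]-4-oxo-2,3,4,5,6,7-hexahydro-1-benzofuran-6-yl]ethenyl}phenyl pivalate
Product: 15 4-{(E)-2-[(2S,3S)-2-[2,4-bis(TBSO)phenyl]-3-[3,5-bis(TBSO)phenyl]-4-hydroxy-2,3-dihydro-1-benzofuran-6-yl]ethenyl}phenyl pivalate, via cross-conjugated dienone 14 (not isolated)
Conditions: LiN(i-Pr)2, THF, −78 °C; then N-tert-butylbenzenesulfinimidoyl chloride, −78 °C to rt
Reagents that add atoms: none
Why: kinetic deprotonation of the vinylogous ester at C5, attack of the enolate on the sulfur electrophile and syn-elimination of the sulfenamide (one-pot ketone dehydrogenation) should give the 5,6-unsaturated dienone, which tautomerises to the phenol with loss of the C6 centre, while pivalate, silyl ethers and the C2/C3 centres are untouched at −78 °C.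

Step 9
Reactants: 15 4-{(E)-2-[(2S,3S)-2-[2,4-bis(TBSO)phenyl]-3-[3,5-bis(TBSO)phenyl]-4-hydroxy-2,3-dihydro-1-benzofuran-6-yl]ethenyl}phenyl pivalate
Product: 16 (2S,3S)-2-[2,4-bis(TBSO)phenyl]-3-[3,5-bis(TBSO)phenyl]-6-[(E)-2-(4-hydroxyphenyl)ethenyl]-2,3-dihydro-1-benzofuran-4-ol
Conditions: i-Bu2AlH, CH2Cl2, −78 °C; aq. KNaC4H4O6 work-up
Reagents that add atoms: none
Why: reductive cleavage of the aryl ester by the aluminium hydride should free the stilbene phenol while aryl silyl ethers and the alkene are inert at −78 °C.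

Step 10
Reactants: 16 (2S,3S)-2-[2,4-bis(TBSO)phenyl]-3-[3,5-bis(TBSO)phenyl]-6-[(E)-2-(4-hydroxyphenyl)ethenyl]-2,3-dihydro-1-benzofuran-4-ol
Product: 17 (2S,3S)-2-[2,4-bis(TBSO)phenyl]-3-[3,5-bis(TBSO)phenyl]-4-(TBSO)-6-{(E)-2-[4-(TBSO)phenyl]ethenyl}-2,3-dihydro-1-benzofuran
Conditions: TBSCl, imidazole, DMF, rt
Reagents that add atoms: tert-butyldimethylsilyl chloride, CC(C)(C)[Si](C)(C)Cl
Why: silylation of both phenols removes the O–H bonds and replaces the electron-poor pivalate position by a para silyloxy donor, which activates the new stilbene for the second annulation.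

Step 11
Reactants: 17 (2S,3S)-2-[2,4-bis(TBSO)phenyl]-3-[3,5-bis(TBSO)phenyl]-4-(TBSO)-6-{(E)-2-[4-(TBSO)phenyl]ethenyl}-2,3-dihydro-1-benzofuran; 10 4-[(E)-2-(4-diazo-3,5-dioxocyclohexyl)ethenyl]phenyl pivalate
Product: 18 4-{(E)-2-[(2S,3S)-3-{(2S,3S)-2-[2,4-bis(TBSO)phenyl]-3-[3,5-bis(TBSO)phenyl]-4-(TBSO)-2,3-dihydro-1-benzofuran-6-yl}-4-oxo-2-[4-(TBSO)phenyl]-2,3,4,5,6,7-hexahydro-1-benzofuran-6-yl]ethenyl}phenyl pivalate (both C6 epimers)
Conditions: Rh2(NTTL)4 (2 mol %; catalyst enantiomer chosen for 18), PhCF3, 60 °C, slow addition of 10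
Reagents that add atoms: none
Why: Proposed new method: Rh2(NTTL)4 turns 10 into an electrophilic rhodium carbenoid at the carbon flanked by the two carbonyl groups (the future C3a), the stilbene carbon that bears the benzofuranyl ring attacks it to give a zwitterion (rhodium-bound 1,3-dione enolate and a benzylic cation held as a quinone-methide-type oxocarbenium by the para silyloxy group), and the enolate oxygen closes the dihydrofuran, so C3a–C3 and O1–C2 form in one stepwise formal [3+2] cycloaddition with loss of N2. The closest known reaction types are the Rh2(OAc)4-catalysed annulation of 2-diazocyclohexane-1,3-diones with enol ethers and aryl alkenes to dihydrofuran-fused cyclohexenones and the enantioselective cyclopropanation of styrenes by cyclic diacyl carbenoids with the same chiral catalyst; new here are a 1,2-diaryl alkene as partner and catalyst control of the absolute configuration. Ring 1 is closed in two stages, intermolecular C–C bond formation and then 5-exo-trig attack of the enolate oxygen on the cationic carbon (exo to its aryl-delocalised double bond). C3 is set in the C–C bond-forming event inside the chiral pocket of the catalyst, which selects one face of the alkene terminus irrespective of the remote ring 2 centres, and C2 is set in the ring closure, where the rotating cation closes with the two aryl groups trans, which is also the outcome of direct collapse from the E-alkene. Regioselectivity needs the cation on the carbon that carries the 4-silyloxyphenyl group and is secured by that para donor, the benzofuranyl ring offering only meta oxygens; chemoselectivity needs the carbenoid to spare the styryl group of 10 and of 18 and is secured by the electron-poor pivalate there against the silyl ether donor of 17 and by slow addition of 10. The C6 centre of the new cyclohexenone is uncontrolled and is erased in step 12.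

Step 12
Reactants: 18 the tetrahydrobenzofuranone of step 11
Product: 20 4-{(E)-2-[(2S,3S)-3-{(2S,3S)-2-[2,4-bis(TBSO)phenyl]-3-[3,5-bis(TBSO)phenyl]-4-(TBSO)-2,3-dihydro-1-benzofuran-6-yl}-4-hydroxy-2-[4-(TBSO)phenyl]-2,3-dihydro-1-benzofuran-6-yl]ethenyl}phenyl pivalate, via cross-conjugated dienone 19 (not isolated)
Conditions: LiN(i-Pr)2, THF, −78 °C; then N-tert-butylbenzenesulfinimidoyl chloride, −78 °C to rt
Reagents that add atoms: none
Why: the same enolate dehydrogenation and tautomerisation as in step 8 should aromatise the cyclohexenone to the benzene ring of unit A, make the styryl group a conjugated stilbene and remove the C6 centre without touching the four ring stereocentres.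

Step 13
Reactants: 20 the phenol of step 12
Product: 21 (2S,3S)-3-[(2S,3S)-2-(2,4-dihydroxyphenyl)-3-(3,5-dihydroxyphenyl)-4-hydroxy-2,3-dihydro-1-benzofuran-6-yl]-2-(4-hydroxyphenyl)-6-[(E)-2-(4-hydroxyphenyl)ethenyl]-2,3-dihydro-1-benzofuran-4-ol (target)
Conditions: K2CO3, MeOH–THF, 40 °C, argon; then 1 M HCl
Reagents that add atoms: none
Why: base-mediated methanolysis should cleave the six aryl silyl ethers and the aryl pivalate in one operation; C3 is not epimerisable and the trans arrangement at C2 is the thermodynamic one, so the configuration should be retained.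

## Compound list

1 | (E)-3-(4-hydroxyphenyl)prop-2-enal | O=C/C=C/c1ccc(O)cc1 | starting material
2 | (E)-3-[4-(oxan-2-yloxy)phenyl]prop-2-enal | O=C/C=C/c1ccc(OC2CCCCO2)cc1 | intermediate
3 | 1-(triphenylphosphoranylidene)propan-2-one | CC(=O)C=P(c1ccccc1)(c1ccccc1)c1ccccc1 | starting material
4 | (3E,5E)-6-[4-(oxan-2-yloxy)phenyl]hexa-3,5-dien-2-one | CC(=O)/C=C/C=C/c1ccc(OC2CCCCO2)cc1 | intermediate
5 | diethyl malonate | CCOC(=O)CC(=O)OCC | starting material
6 | ethyl 2,4-dioxo-6-{(E)-2-[4-(oxan-2-yloxy)phenyl]ethenyl}cyclohexane-1-carboxylate (formed as sodium enolate) | CCOC(=O)C1C(/C=C/c2ccc(OC3CCCCO3)cc2)CC(=O)CC1=O | intermediate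
7 | 2,4-dioxo-6-{(E)-2-[4-(oxan-2-yloxy)phenyl]ethenyl}cyclohexane-1-carboxylic acid | OC(=O)C1C(/C=C/c2ccc(OC3CCCCO3)cc2)CC(=O)CC1=O | intermediate
8 | 5-[(E)-2-(4-hydroxyphenyl)ethenyl]cyclohexane-1,3-dione | O=C1CC(/C=C/c2ccc(O)cc2)CC(=O)C1 | intermediate
9 | 2-diazo-5-[(E)-2-(4-hydroxyphenyl)ethenyl]cyclohexane-1,3-dione | [N-]=[N+]=C1C(=O)CC(/C=C/c2ccc(O)cc2)CC1=O | intermediate
10 | 4-[(E)-2-(4-diazo-3,5-dioxocyclohexyl)ethenyl]phenyl pivalate | CC(C)(C)C(=O)Oc1ccc(/C=C/C2CC(=O)C(=[N+]=[N-])C(=O)C2)cc1 | intermediate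
11 | oxyresveratrol | Oc1cc(O)cc(/C=C/c2ccc(O)cc2O)c1 | starting material
12 | tetrakis-O-TBS oxyresveratrol | CC(C)(C)[Si](C)(C)Oc1cc(O[Si](C)(C)C(C)(C)C)cc(/C=C/c2ccc(O[Si](C)(C)C(C)(C)C)cc2O[Si](C)(C)C(C)(C)C)c1 | intermediate
13 | ring 2 tetrahydrobenzofuran-4-one, (2S,3S), C6 epimers | CC(C)(C)C(=O)Oc1ccc(/C=C/C2CC(=O)C3=C(C2)O[C@H](c2ccc(O[Si](C)(C)C(C)(C)C)cc2O[Si](C)(C)C(C)(C)C)[C@H]3c2cc(O[Si](C)(C)C(C)(C)C)cc(O[Si](C)(C)C(C)(C)C)c2)cc1 | intermediate
14 | 5,6-didehydro dienone of 13 | CC(C)(C)C(=O)Oc1ccc(/C=C/C2=CC(=O)C3=C(C2)O[C@H](c2ccc(O[Si](C)(C)C(C)(C)C)cc2O[Si](C)(C)C(C)(C)C)[C@H]3c2cc(O[Si](C)(C)C(C)(C)C)cc(O[Si](C)(C)C(C)(C)C)c2)cc1 | intermediate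
15 | ring 2 phenol with 4-pivaloyloxystyryl group | CC(C)(C)C(=O)Oc1ccc(/C=C/c2cc(O)c3c(c2)O[C@H](c2ccc(O[Si](C)(C)C(C)(C)C)cc2O[Si](C)(C)C(C)(C)C)[C@H]3c2cc(O[Si](C)(C)C(C)(C)C)cc(O[Si](C)(C)C(C)(C)C)c2)cc1 | intermediate
16 | ring 2 bisphenol stilbene | Oc1ccc(/C=C/c2cc(O)c3c(c2)O[C@H](c2ccc(O[Si](C)(C)C(C)(C)C)cc2O[Si](C)(C)C(C)(C)C)[C@H]3c2cc(O[Si](C)(C)C(C)(C)C)cc(O[Si](C)(C)C(C)(C)C)c2)cc1 | intermediate
17 | hexakis-O-TBS ring 2 stilbene | CC(C)(C)[Si](C)(C)Oc1ccc(/C=C/c2cc(O[Si](C)(C)C(C)(C)C)c3c(c2)O[C@H](c2ccc(O[Si](C)(C)C(C)(C)C)cc2O[Si](C)(C)C(C)(C)C)[C@H]3c2cc(O[Si](C)(C)C(C)(C)C)cc(O[Si](C)(C)C(C)(C)C)c2)cc1 | intermediate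
18 | ring 1 tetrahydrobenzofuran-4-one, all four ring centres S, C6 epimers | CC(C)(C)C(=O)Oc1ccc(/C=C/C2CC(=O)C3=C(C2)O[C@H](c2ccc(O[Si](C)(C)C(C)(C)C)cc2)[C@H]3c2cc(O[Si](C)(C)C(C)(C)C)c3c(c2)O[C@H](c2ccc(O[Si](C)(C)C(C)(C)C)cc2O[Si](C)(C)C(C)(C)C)[C@H]3c2cc(O[Si](C)(C)C(C)(C)C)cc(O[Si](C)(C)C(C)(C)C)c2)cc1 | intermediate
19 | 5,6-didehydro dienone of 18 | CC(C)(C)C(=O)Oc1ccc(/C=C/C2=CC(=O)C3=C(C2)O[C@H](c2ccc(O[Si](C)(C)C(C)(C)C)cc2)[C@H]3c2cc(O[Si](C)(C)C(C)(C)C)c3c(c2)O[C@H](c2ccc(O[Si](C)(C)C(C)(C)C)cc2O[Si](C)(C)C(C)(C)C)[C@H]3c2cc(O[Si](C)(C)C(C)(C)C)cc(O[Si](C)(C)C(C)(C)C)c2)cc1 | intermediate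
20 | protected trimer (six TBS ethers, one pivalate, free C4–OH of ring 1) | CC(C)(C)C(=O)Oc1ccc(/C=C/c2cc(O)c3c(c2)O[C@H](c2ccc(O[Si](C)(C)C(C)(C)C)cc2)[C@H]3c2cc(O[Si](C)(C)C(C)(C)C)c3c(c2)O[C@H](c2ccc(O[Si](C)(C)C(C)(C)C)cc2O[Si](C)(C)C(C)(C)C)[C@H]3c2cc(O[Si](C)(C)C(C)(C)C)cc(O[Si](C)(C)C(C)(C)C)c2)cc1 | intermediate
21 | CNP0118407.1 | Oc1ccc(/C=C/c2cc(O)c3c(c2)O[C@H](c2ccc(O)cc2)[C@H]3c2cc(O)c3c(c2)O[C@H](c2ccc(O)cc2O)[C@H]3c2cc(O)cc(O)c2)cc1 | target

## Step count and risks

Total steps: 13. Longest linear sequence: 12 (steps 1–5 and 7–13).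

Step 11 (labelled). What may go wrong: poor facial selectivity of the carbenoid addition, so that both trans arrangements of ring 1 form. Fallback with known chemistry: starting from 17, the annulation with 10 is run with achiral Rh2(OAc)4, which should give 18 together with the ring 1 (2R,3R) diastereomer of 18 F1. The mixture is taken through the conditions of step 12, the diastereomeric dienone F2 not being isolated, to give 20 and the ring 1 (2R,3R) diastereomer of 20 F3. Ring 2 is fixed, so 20 and F3 are diastereomers and are separated by preparative HPLC. The route is rejoined at 20.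

Step 7 (labelled). What may go wrong: low enantioselectivity in the first annulation. Fallback with known chemistry: starting from 12, the annulation with 10 under Rh2(OAc)4 should give 13 together with the (2R,3R) counterpart of 13 F4. The conditions of step 8 then give racemic material through the (2R,3R) dienone F5, that is 15 and the enantiomer of 15 F6. These are resolved by preparative HPLC on a chiral stationary phase. The route is rejoined at 15.

Step 12. What may go wrong: unselective enolisation, attack of the amide base on the pivalate, or reaction of the liberated phenoxide with the sulfur electrophile on the most elaborate substrate. Fallback: starting from 18, soft enolisation with Me3SiOTf and Et3N in CH2Cl2 at −20 °C should give the 4-trimethylsilyloxy diene of 18 F7. Saegusa–Ito dehydrogenation with Pd(OAc)2 in MeCN at rt then gives dienone 19, which tautomerises to the phenol. The route is rejoined at 20.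

## Further compounds

F1 | step 11 | ring 1 (2R,3R) diastereomer of 18 | CC(C)(C)C(=O)Oc1ccc(/C=C/C2CC(=O)C3=C(C2)O[C@@H](c2ccc(O[Si](C)(C)C(C)(C)C)cc2)[C@@H]3c2cc(O[Si](C)(C)C(C)(C)C)c3c(c2)O[C@H](c2ccc(O[Si](C)(C)C(C)(C)C)cc2O[Si](C)(C)C(C)(C)C)[C@H]3c2cc(O[Si](C)(C)C(C)(C)C)cc(O[Si](C)(C)C(C)(C)C)c2)cc1
F2 | step 11 | ring 1 (2R,3R) diastereomer of dienone 19 | CC(C)(C)C(=O)Oc1ccc(/C=C/C2=CC(=O)C3=C(C2)O[C@@H](c2ccc(O[Si](C)(C)C(C)(C)C)cc2)[C@@H]3c2cc(O[Si](C)(C)C(C)(C)C)c3c(c2)O[C@H](c2ccc(O[Si](C)(C)C(C)(C)C)cc2O[Si](C)(C)C(C)(C)C)[C@H]3c2cc(O[Si](C)(C)C(C)(C)C)cc(O[Si](C)(C)C(C)(C)C)c2)cc1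
F3 | step 11 | ring 1 (2R,3R) diastereomer of 20 | CC(C)(C)C(=O)Oc1ccc(/C=C/c2cc(O)c3c(c2)O[C@@H](c2ccc(O[Si](C)(C)C(C)(C)C)cc2)[C@@H]3c2cc(O[Si](C)(C)C(C)(C)C)c3c(c2)O[C@H](c2ccc(O[Si](C)(C)C(C)(C)C)cc2O[Si](C)(C)C(C)(C)C)[C@H]3c2cc(O[Si](C)(C)C(C)(C)C)cc(O[Si](C)(C)C(C)(C)C)c2)cc1
F4 | step 7 | (2R,3R) counterpart of 13 | CC(C)(C)C(=O)Oc1ccc(/C=C/C2CC(=O)C3=C(C2)O[C@@H](c2ccc(O[Si](C)(C)C(C)(C)C)cc2O[Si](C)(C)C(C)(C)C)[C@@H]3c2cc(O[Si](C)(C)C(C)(C)C)cc(O[Si](C)(C)C(C)(C)C)c2)cc1
F5 | step 7 | (2R,3R) counterpart of dienone 14 | CC(C)(C)C(=O)Oc1ccc(/C=C/C2=CC(=O)C3=C(C2)O[C@@H](c2ccc(O[Si](C)(C)C(C)(C)C)cc2O[Si](C)(C)C(C)(C)C)[C@@H]3c2cc(O[Si](C)(C)C(C)(C)C)cc(O[Si](C)(C)C(C)(C)C)c2)cc1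
F6 | step 7 | enantiomer of 15 | CC(C)(C)C(=O)Oc1ccc(/C=C/c2cc(O)c3c(c2)O[C@@H](c2ccc(O[Si](C)(C)C(C)(C)C)cc2O[Si](C)(C)C(C)(C)C)[C@@H]3c2cc(O[Si](C)(C)C(C)(C)C)cc(O[Si](C)(C)C(C)(C)C)c2)cc1
F7 | step 12 | 4-trimethylsilyloxy diene of 18 | CC(C)(C)C(=O)Oc1ccc(/C=C/C2C=C(O[Si](C)(C)C)C3=C(C2)O[C@H](c2ccc(O[Si](C)(C)C(C)(C)C)cc2)[C@H]3c2cc(O[Si](C)(C)C(C)(C)C)c3c(c2)O[C@H](c2ccc(O[Si](C)(C)C(C)(C)C)cc2O[Si](C)(C)C(C)(C)C)[C@H]3c2cc(O[Si](C)(C)C(C)(C)C)cc(O[Si](C)(C)C(C)(C)C)c2)cc1
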